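## The problem

The target (27) is a furanoheliangolide built on a ten-membered carbocycle C1–C10 (ring A, germacrane numbering). An oxygen bridge from C3 to C10 makes O, C10, C1, C2 and C3 a 3(2H)-furanone (ring B), and a trans α-methylene-γ-butyrolactone is fused at C6/C7 (ring C). Ring A must be closed although it holds a Z-configured trisubstituted C4=C5 alkene carrying the C15 hydroxymethyl group, a quaternary ether carbon C10, and the methacrylate-bearing C8. All four stereocentres are R. C6 and C7 are neighbours and can be set together in an open chain by an auxiliary. C8 and C10 lie on the far side of ring A and, unless made before ring closure, can only be controlled by C6/C7 through the conformation of a medium ring. The fragile groups are: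

- the α-methylene lactone, a Michael acceptor whose C7–H becomes α to a ketone and γ to the enoate as soon as C8 is a carbonyl, so that base would move the double bond into ring C;
- the methacrylate, the allylic C6–O lactone bond, and the Z alkene conjugated to the dienone of ring B;
- the primary allylic alcohol.

The enabling feature is the 1,4 relation between the C1 carbonyl of ring B and the oxygenated C8 across the C9–C10 bond. With C8 as a ketone, C9 and C10 are both enolate carbons, and the enol form at C10 is an aromatic 2-methyl-3-oxyfuran. An oxidative union of these two enolate carbons would form the quaternary centre, the furanone and ring A in one event.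

## Retrosynthesis

**End game, 27 back to 21.** The O15 silyl ether of 26 is removed last. The C11=C13 double bond of 26 is traced to the phenylsulfanylmethyl group of 24 (C13–S bond, sulfoxide elimination), the C8 ester to alcohol 22 and methacryloyl chloride 23, and the C8–H bond to ketone 21. Carrying C13 as a sulfide costs one step, but it removes the Michael acceptor and the doubly activated C7–H from every step that uses base, an oxidant or hydride. The reduction must be selective for C8 over C1 and must add hydride to the α face.

**Key disconnection, 21 back to 20 (C9–C10).** Cutting C9–C10 of diketone 21 gives two enol ethers, the 3-silyloxyfuran of C1/C10 and the enol ether of the C8 methyl ketone, tied through a diisopropylsilylene unit in the eleven-membered silacycle 20. Against the neighbouring cuts (C2–C3, C4–C5, C8–C9), this one creates the quaternary C10, ring B in its final oxidation state and ring A together, and it turns a ten-membered closure into a seven-membered one. The precursor has no stereocentre at C10 and is an open-chain furanone–ketone. The forward reaction has to couple C9 with C10 rather than with a second molecule, and on the correct furan face.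

**Tether, 20 back to 17 and 18 (two Si–O bonds).** The bis-enol ether comes from furanone–methyl ketone 17 and dichlorodiisopropylsilane 18. The furanone is far more acidic than the ketone, so the two Si–O bonds can be made in a fixed order. The second needs kinetic enolisation of the methyl ketone at C9 in the presence of C7–H and the lactone. With the plain α-methylene lactone this would be indefensible; with C11 saturated it is ordinary kinetic enolate chemistry.

**Ring B, 17 back to 16, then to 14, 15 and CO (O–C3, C2–C3 and C3–C4).** The furanone is the cycloisomer of γ-hydroxy alkynone 16. This in turn is the carbonylative coupling product of Z-alkenyl iodide 14, but-3-yn-2-ol 15 and carbon monoxide, which becomes C3. Installing ring B late keeps its acidic C10–H and its dienone out of the earlier enolate steps. It also fixes the Z geometry, because the iodide already has iodine cis to C6. The alternative, an aldol on a Z-enal that already carries the furanone, would expose both to boron enolate and cuprate chemistry.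

**Ketone and masked methylene, 14 back to 12 and 11 (C8–C9 and C11–C13).** The methyl ketone is the cuprate product of the acid chloride of 12. The C13 carbon is introduced by alkylating the dianion of paraconic acid 11, where the carboxylate shields C7–H and directs the electrophile trans. The order matters: once C8 is a ketone, the lactone α-carbon can no longer be deprotonated selectively.

**Lactone stereocentres, 11 back to 9, then to 7 and 4 (C6–C7 and the lactone C–O bond).** The trans-lactone is the lactonised Evans syn-aldol adduct of succinate imide 7 (from 5 and 6) and Z-iodoenal 4. A metal-mediated 2-(alkoxycarbonyl)allylation of the aldehyde would reach an α-methylene lactone in one step. It would, however, give the cis relation by default and leave the absolute configuration to a catalyst that is less well established than the auxiliary.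

**Z-iodoenal, 4 back to 3, 2 and 1.** The aldehyde comes from allylic alcohol 3, made by hydroxyl-directed anti-hydroalumination and iodination of the mono-silylated butynediol 2, itself from but-2-yne-1,4-diol 1. The anti addition fixes the alkene geometry four steps into the route and it is never at risk afterwards.

## Roads not taken

**Alternative 1:** The cut is the C3–C8 bond of a cis-fused decalin diol A1. Forward, Pb(OAc)4 cleaves the ring-fusion glycol and opens ring A as the 1,3,8-trione A2, from which ring B would follow by desilylation at O10 and cyclodehydration onto C3.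

- Merits: the ring is opened rather than closed, so there is no entropic penalty and no dilution. The Z alkene is inherited from a cyclohexene, and the C10 carbinol is set on a rigid bicycle. In ring formation and in control of C10 this road is better than the chosen one.
- Weak points: A2 holds a β-diketone (C1/C3) whose C2 can attack C8 across the ring. Its C10 oxygen is β to the C8 ketone, so elimination towards C9 or retro-aldol cleavage of C9–C10 threatens once silicon is off. The α-methylene lactone sits γ to that same ketone throughout. A1 needs two tertiary ring-fusion carbinols, the quaternary C10 and the trans-lactone on one decalin, which is a long synthesis.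
- Comparison: the chosen plan sets against this a precursor assembled from small acyclic pieces and a ring B that emerges without a separate step, and accepts in exchange an untested closure.

**Alternative 2:** The cut is C2–C3. Forward, the enolate of the C10 acetyl group in the nine-membered lactone A3 attacks the lactone carbonyl C3, and loss of water gives ring B and ring A together as A4.

- Merits: C8 and C10 are made in an open chain by reagent control and enter the closure already correct, and A4 is at the final oxidation level at C8. On stereocontrol and on the length of the end game this road is better than the chosen one.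
- Weak points: A3 is a nine-membered lactone of a tertiary α-acyl carbinol with a Z enoate, one of the least favourable esterifications. The key step needs a ketone enolate in the presence of the α-methylene lactone. Conjugate addition of C2 to C5 (a seven-membered ring) competes with acyl transfer, and the tetrahedral intermediate can revert before it dehydrates.
- Comparison: the chosen plan offers precursors that are easy to reach and a closure that needs no base, and pays with substrate-controlled stereochemistry at C8 and C10.

**Alternative 3:** The cut is C4=C5. Forward, ring-closing metathesis of diene A5 with a ruthenium alkylidene such as the second-generation Grubbs catalyst gives A6.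

- Merits: ring B and all four stereocentres are in place before closure, the step is catalytic and redox-neutral, and A5 can be made convergently. In convergence and in early stereocontrol it is better than the chosen plan.
- Weak points: the reacting 1,1-disubstituted alkene is hindered and conjugated to the furanone, and the product is a trisubstituted alkene in a ten-membered ring whose Z geometry would rest on ring strain alone. The exocyclic lactone methylene cannot be present during metathesis, so A6 lacks C13. Installing C13 by enolate chemistry next to the finished furanone is the operation the chosen route avoids.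
- Comparison: the chosen plan fixes the Z geometry at the outset and carries C13 masked from an early, simple intermediate.

Key step: step 12

Remarks on the chemistry:

- Germacrane numbering (C1–C15) is used for all fragments that contain target carbons; TBS is tert-butyldimethylsilyl.
- But-3-yn-2-ol is used as the racemate, so 16 and 17 are mixtures of C10 epimers; C10 becomes planar in step 11, so the mixture has no consequence.
- Metal enolates, alkoxides and aluminates formed in a flask are treated as reactive species and described in the Why lines; covalent intermediates of telescoped operations are numbered.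

## Steps

Step 1
Reactants: 1 but-2-yne-1,4-diol
Product: 2 4-(TBS-oxy)but-2-yn-1-ol
Conditions: NaH (1.0 equiv), THF, 0 °C to rt; TBSCl (1.0 equiv)
Reagents that add atoms: tert-butyl(chloro)dimethylsilane (TBSCl), CC(C)(C)[Si](C)(C)Cl
Why: Monosilylation of a symmetrical diol through its sparingly soluble monosodium alkoxide (O-silylation), which reacts before it equilibrates to the dialkoxide.

Step 2
Reactants: 2 4-(TBS-oxy)but-2-yn-1-ol
Product: 3 (2Z)-4-(TBS-oxy)-3-iodobut-2-en-1-ol
Conditions: NaAlH2(OCH2CH2OCH3)2, THF, 0 °C to rt; then I2, THF, −78 to 0 °C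
Reagents that add atoms: iodine, II
Why: Hydroxyl-directed anti-hydroalumination of the propargylic alcohol places aluminium on the distal alkyne carbon (C4) in a five-membered alkoxyaluminate, and iodinolysis with retention gives the Z-iodoalkene with iodine cis to C6, the geometry the later C3–C4 bond requires.

Step 3
Reactants: 3 (2Z)-4-(TBS-oxy)-3-iodobut-2-en-1-ol
Product: 4 (2Z)-4-(TBS-oxy)-3-iodobut-2-enal
Conditions: Dess–Martin periodinane, CH2Cl2, 0 °C to rt
Reagents that add atoms: none
Why: Dess–Martin oxidation of a primary allylic alcohol under non-basic conditions; the Z geometry should hold if the aldehyde is used directly.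

Step 4
Reactants: 5 (4S)-4-benzyl-1,3-oxazolidin-2-one; 6 methyl 4-chloro-4-oxobutanoate
Product: 7 methyl 4-[(4S)-4-benzyl-2-oxo-1,3-oxazolidin-3-yl]-4-oxobutanoate
Conditions: n-BuLi, THF, −78 °C; then 6, −78 to 0 °C
Reagents that add atoms: none
Why: N-Acylation of the lithiated oxazolidinone by the acid chloride, the standard preparation of Evans imides.

Step 5
Reactants: 7 methyl 4-[(4S)-4-benzyl-2-oxo-1,3-oxazolidin-3-yl]-4-oxobutanoate; 4 (2Z)-4-(TBS-oxy)-3-iodobut-2-enal
Product: 9 (4S)-4-benzyl-3-{[(2S,3S)-2-[(1Z)-3-(TBS-oxy)-2-iodoprop-1-en-1-yl]-5-oxooxolan-3-yl]carbonyl}-1,3-oxazolidin-2-one (trans-lactone imide), via syn-aldol adduct 8 (not isolated)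
Conditions: Bu2BOSO2CF3, iPr2NEt, CH2Cl2, −78 to 0 °C; then 4, −78 to 0 °C; pH 7 buffer, MeOH, H2O2; then PPTS (cat.), CH2Cl2, rt
Reagents that add atoms: none
Why: Evans syn-aldol reaction: the imide is enolised selectively (not the ester) to the Z boron enolate, and the (S)-benzyl auxiliary directs the aldehyde through a closed Zimmerman–Traxler transition state, setting C6 and C7 together; the syn adduct then lactonises onto the methyl ester to give the trans-lactone.

Step 6
Reactants: 9 trans-lactone imide
Product: 11 (2S,3S)-2-[(1Z)-3-(TBS-oxy)-2-iodoprop-1-en-1-yl]-5-oxooxolane-3-carboxylic acid, via peroxy acid 10 (not isolated)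
Conditions: LiOH, H2O2, THF/H2O, 0 °C; Na2SO3; then 1 M HCl to pH 3
Reagents that add atoms: hydrogen peroxide, OO
Why: Hydroperoxide attacks the exocyclic imide carbonyl selectively (Evans auxiliary cleavage), sulfite reduces the peroxy acid, and acidification re-closes any lactone opened by hydroxide.

Step 7
Reactants: 11 (2S,3S)-2-[(1Z)-3-(TBS-oxy)-2-iodoprop-1-en-1-yl]-5-oxooxolane-3-carboxylic acid
Product: 12 (2S,3S,4S)-2-[(1Z)-3-(TBS-oxy)-2-iodoprop-1-en-1-yl]-5-oxo-4-[(phenylsulfanyl)methyl]oxolane-3-carboxylic acid
Conditions: NaN(SiMe3)2 (2.2 equiv), THF, −78 °C; PhSCH2Cl, Bu4NI (cat.), −78 to −30 °C; then 1 M HCl (work-up)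
Reagents that add atoms: chloromethyl phenyl sulfide, ClCSc1ccccc1
Why: Two equivalents of base give the carboxylate–lactone enolate dianion (the carboxylate shields C7–H), and C-alkylation at C11 occurs anti to the C7 carboxylate, as in the known α-alkylation of paraconic acids; the sulfide is the masked C11=C13 methylene and its C11 centre is erased in step 15.

Step 8
Reactants: 12 (2S,3S,4S)-2-[(1Z)-3-(TBS-oxy)-2-iodoprop-1-en-1-yl]-5-oxo-4-[(phenylsulfanyl)methyl]oxolane-3-carboxylic acid
Product: 14 (3S,4S,5S)-4-acetyl-5-[(1Z)-3-(TBS-oxy)-2-iodoprop-1-en-1-yl]-3-[(phenylsulfanyl)methyl]oxolan-2-one, via acid chloride 13 (not isolated)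
Conditions: 1-chloro-N,N,2-trimethylprop-1-en-1-amine, CH2Cl2, 0 °C; then Me2CuLi (1.2 equiv), Et2O, −78 °C
Reagents that add atoms: lithium dimethylcuprate, [Li+].C[Cu-]C
Why: Neutral acid chloride formation followed by acyl substitution with a lithium dialkylcuprate, which stops at the ketone and at −78 °C should leave lactone, alkenyl iodide and sulfide untouched; the trans C6/C7 arrangement is also the thermodynamic one should C7 enolise.

Step 9
Reactants: 14 (3S,4S,5S)-4-acetyl-5-[(1Z)-3-(TBS-oxy)-2-iodoprop-1-en-1-yl]-3-[(phenylsulfanyl)methyl]oxolan-2-one; 15 but-3-yn-2-ol (racemic)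
Product: 16 (3S,4S,5R)-4-acetyl-5-[(1Z)-2-(TBS-oxymethyl)-6-hydroxy-3-oxohept-1-en-4-yn-1-yl]-3-[(phenylsulfanyl)methyl]oxolan-2-one (both carbinol epimers)
Conditions: PdCl2(PPh3)2 (5 mol %), CuI (10 mol %), Et3N, CO (1 atm), THF, rt
Reagents that add atoms: carbon monoxide, [C-]#[O+]
Why: Carbonylative Sonogashira coupling: zerovalent palladium inserts into the alkenyl iodide with retention, CO insertion gives the acylpalladium species, and the copper acetylide is acylated, so that C3 ends up cis to C6.

Step 10
Reactants: 16 γ-hydroxy alkynone
Product: 17 (3S,4S,5R)-4-acetyl-5-[(1Z)-3-(TBS-oxy)-2-(5-methyl-4-oxo-4,5-dihydrofuran-2-yl)prop-1-en-1-yl]-3-[(phenylsulfanyl)methyl]oxolan-2-one (C10 epimers)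
Conditions: (4-CF3C6H4)3PAuCl (5 mol %), AgOSO2CF3 (5 mol %), toluene, rt
Reagents that add atoms: none
Why: Known gold-catalysed cycloisomerisation of γ-hydroxy alkynones to 3(2H)-furanones (formal oxygen transfer to C1 and cyclodehydration of the C10 hydroxyl onto C3); the C10 epimers converge in step 11.

Step 11
Reactants: 17 furanone methyl ketone; 18 dichlorodiisopropylsilane
Product: 20 diisopropylsilylene-bridged bis-enol ether (eleven-membered silacycle linking the furan 3-oxygen at C1 to the enol ether oxygen at C8; 6R,7S,11S; Z C4=C5), via chlorosilyl furyl ether 19 (not isolated)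
Conditions: LiN(SiMe3)2 (1.0 equiv), THF, −78 °C; 18 (1.1 equiv), −78 to 0 °C; then added slowly to LiN(iPr)2 (1.1 equiv), THF (2 mM), −78 to −20 °C
Reagents that add atoms: none
Why: Stepwise formation of an unsymmetrical silyl bis-enol ether: the much more acidic C10–H is removed first and the aromatic 3-furanolate is O-silylated by one Si–Cl bond (the second is slowed by the isopropyl groups); kinetic deprotonation of the methyl ketone at C9 by the hindered amide, with inverse addition and high dilution, is then followed by intramolecular O-silylation, and with C11 saturated there is neither a Michael acceptor nor a doubly activated C7–H.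

Step 12
Reactants: 20 diisopropylsilylene-bridged bis-enol ether
Product: 21 (4Z,6R,7S,10R,11S)-15-(TBS-oxy)-3,10-epoxy-1,8-dioxo-13-(phenylsulfanyl)germacra-2,4-dien-12,6-olide (8-oxo core)
Conditions: (NH4)2Ce(NO3)6 (2.2 equiv), NaHCO3 (4.4 equiv), MeCN/EtCN, −30 °C
Reagents that add atoms: none
Why: Proposed new method: the tetravalent cerium salt should remove one electron from the more electron-rich enol ether, the 3-silyloxyfuran, and the radical cation is attacked at C10 by the tethered enol ether carbon C9; a second one-electron oxidation and loss of silicon as iPr2Si(OH)2 then unveil the C1 and C8 carbonyl groups. The closest known reaction type is the (NH4)2Ce(NO3)6-mediated heterocoupling of dialkylsilyl bis-enol ethers of two ketones to 1,4-diketones, quaternary centres included; new here are the heteroaromatic partner, which is dearomatised to the 3(2H)-furanone, and the transannular setting. Ring A closes in a 7-endo-trig mode through the seven-membered array C9–C8–O–Si–O–C1–C10, which contracts the eleven-membered silacycle to the ten-membered carbocycle once silicon has left. The new stereocentre C10 is under substrate control: the C6/C7 trans-lactone and the Z C4=C5 bond fix the conformation of the silacycle so that the tether, and with it C9, lies over one furan face, expected to be the one that gives 10R. The step needs heterocoupling, attack at C10 rather than C3, and survival of the sulfide; the tether secures the first two (C3 is out of reach of a seven-membered transition structure), and the aryl sulfide is oxidised at a clearly higher potential than the silyloxyfuran. NaHCO3 keeps the acidic oxidant from hydrolysing the enol ethers before electron transfer.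

Step 13
Reactants: 21 8-oxo core
Product: 22 (4Z,6R,7R,8R,10R,11S)-15-(TBS-oxy)-3,10-epoxy-8-hydroxy-1-oxo-13-(phenylsulfanyl)germacra-2,4-dien-12,6-olide
Conditions: NaBH4, CeCl3·7H2O, MeOH/CH2Cl2, −78 °C
Reagents that add atoms: none
Why: Luche reduction: the cerium-activated C8 ketone is reduced while the vinylogous ester carbonyl C1 and the lactone are much less electrophilic, and the masked lactone offers no conjugate acceptor; hydride should enter from the α face that carries H7, anti to C11 on the neighbouring C7, giving the 8β (8R) alcohol.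

Step 14
Reactants: 22 8β-alcohol; 23 methacryloyl chloride
Product: 24 (4Z,6R,7R,8R,10R,11S)-15-(TBS-oxy)-3,10-epoxy-8-(2-methylprop-2-enoyloxy)-1-oxo-13-(phenylsulfanyl)germacra-2,4-dien-12,6-olide
Conditions: Et3N, DMAP (cat.), CH2Cl2, −20 to 0 °C
Reagents that add atoms: none
Why: DMAP-catalysed acylation of a secondary alcohol by an acid chloride; it is run cold and promptly so that esterification outruns translactonisation of the 8β-hydroxyl onto C12.

Step 15
Reactants: 24 methacrylate sulfide
Product: 26 (4Z,6R,7R,8R,10R)-15-(TBS-oxy)-3,10-epoxy-8-(2-methylprop-2-enoyloxy)-1-oxogermacra-2,4,11(13)-trien-12,6-olide, via sulfoxide 25 (not isolated)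
Conditions: mCPBA (1.0 equiv), CH2Cl2, −78 °C; then toluene, 90 °C
Reagents that add atoms: none
Why: Oxidation of the sulfide to the sulfoxide is much faster than epoxidation of the electron-poor alkenes, and thermal syn-elimination (sulfoxide pyrolysis) can only use C11–H, so the exocyclic C11=C13 bond forms regiospecifically.

Step 16
Reactants: 26 O15-silylated target
Product: 27 (4Z,6R,7R,8R,10R)-3,10-epoxy-15-hydroxy-8-(2-methylprop-2-enoyloxy)-1-oxogermacra-2,4,11(13)-trien-12,6-olide (target)
Conditions: HF·pyridine, pyridine, THF, 0 °C to rt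
Reagents that add atoms: none
Why: Fluoride cleavage of the primary silyl ether under buffered conditions that spare the methacrylate, the α-methylene lactone and the furanone.

## Compound list

1 | but-2-yne-1,4-diol | OCC#CCO | starting material
2 | 4-{[tert-butyl(dimethyl)silyl]oxy}but-2-yn-1-ol | OCC#CCO[Si](C)(C)C(C)(C)C | intermediate
3 | (2Z)-4-{[tert-butyl(dimethyl)silyl]oxy}-3-iodobut-2-en-1-ol | OC/C=C(\I)CO[Si](C)(C)C(C)(C)C | intermediate
4 | (2Z)-4-{[tert-butyl(dimethyl)silyl]oxy}-3-iodobut-2-enal | O=C/C=C(\I)CO[Si](C)(C)C(C)(C)C | intermediate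
5 | (4S)-4-benzyl-1,3-oxazolidin-2-one | O=C1N[C@@H](Cc2ccccc2)CO1 | starting material
6 | methyl 4-chloro-4-oxobutanoate | COC(=O)CCC(=O)Cl | starting material
7 | methyl 4-[(4S)-4-benzyl-2-oxo-1,3-oxazolidin-3-yl]-4-oxobutanoate | COC(=O)CCC(=O)N1[C@@H](Cc2ccccc2)COC1=O | intermediate
8 | methyl (3S,4S,5Z)-3-{[(4S)-4-benzyl-2-oxo-1,3-oxazolidin-3-yl]carbonyl}-7-{[tert-butyl(dimethyl)silyl]oxy}-4-hydroxy-6-iodohept-5-enoate (syn-aldol adduct) | COC(=O)C[C@@H]([C@H](O)/C=C(\I)CO[Si](C)(C)C(C)(C)C)C(=O)N1[C@@H](Cc2ccccc2)COC1=O | intermediate (not isolated)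
9 | (4S)-4-benzyl-3-{[(2S,3S)-2-[(1Z)-3-{[tert-butyl(dimethyl)silyl]oxy}-2-iodoprop-1-en-1-yl]-5-oxooxolan-3-yl]carbonyl}-1,3-oxazolidin-2-one | I/C(CO[Si](C)(C)C(C)(C)C)=C\[C@H]1OC(=O)C[C@@H]1C(=O)N2[C@@H](Cc3ccccc3)COC2=O | intermediate
10 | (2S,3S)-2-[(1Z)-3-{[tert-butyl(dimethyl)silyl]oxy}-2-iodoprop-1-en-1-yl]-5-oxooxolane-3-carboperoxoic acid | I/C(CO[Si](C)(C)C(C)(C)C)=C\[C@H]1OC(=O)C[C@@H]1C(=O)OO | intermediate (not isolated)
11 | (2S,3S)-2-[(1Z)-3-{[tert-butyl(dimethyl)silyl]oxy}-2-iodoprop-1-en-1-yl]-5-oxooxolane-3-carboxylic acid | I/C(CO[Si](C)(C)C(C)(C)C)=C\[C@H]1OC(=O)C[C@@H]1C(=O)O | intermediate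
12 | (2S,3S,4S)-2-[(1Z)-3-{[tert-butyl(dimethyl)silyl]oxy}-2-iodoprop-1-en-1-yl]-5-oxo-4-[(phenylsulfanyl)methyl]oxolane-3-carboxylic acid | I/C(CO[Si](C)(C)C(C)(C)C)=C\[C@H]1OC(=O)[C@@H](CSc2ccccc2)[C@@H]1C(=O)O | intermediate
13 | (2S,3S,4S)-2-[(1Z)-3-{[tert-butyl(dimethyl)silyl]oxy}-2-iodoprop-1-en-1-yl]-5-oxo-4-[(phenylsulfanyl)methyl]oxolane-3-carbonyl chloride | I/C(CO[Si](C)(C)C(C)(C)C)=C\[C@H]1OC(=O)[C@@H](CSc2ccccc2)[C@@H]1C(=O)Cl | intermediate (not isolated)
14 | (3S,4S,5S)-4-acetyl-5-[(1Z)-3-{[tert-butyl(dimethyl)silyl]oxy}-2-iodoprop-1-en-1-yl]-3-[(phenylsulfanyl)methyl]oxolan-2-one | I/C(CO[Si](C)(C)C(C)(C)C)=C\[C@H]1OC(=O)[C@@H](CSc2ccccc2)[C@@H]1C(C)=O | intermediate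
15 | but-3-yn-2-ol (racemic) | CC(O)C#C | starting material
16 | (3S,4S,5R)-4-acetyl-5-[(1Z)-2-({[tert-butyl(dimethyl)silyl]oxy}methyl)-6-hydroxy-3-oxohept-1-en-4-yn-1-yl]-3-[(phenylsulfanyl)methyl]oxolan-2-one (both epimers at the carbinol, C10) | CC(O)C#CC(=O)/C(CO[Si](C)(C)C(C)(C)C)=C\[C@H]1OC(=O)[C@@H](CSc2ccccc2)[C@@H]1C(C)=O | intermediate
17 | (3S,4S,5R)-4-acetyl-5-[(1Z)-3-{[tert-butyl(dimethyl)silyl]oxy}-2-(5-methyl-4-oxo-4,5-dihydrofuran-2-yl)prop-1-en-1-yl]-3-[(phenylsulfanyl)methyl]oxolan-2-one (both epimers at the furanone CH, C10) | CC1OC(=CC1=O)/C(CO[Si](C)(C)C(C)(C)C)=C\[C@H]2OC(=O)[C@@H](CSc3ccccc3)[C@@H]2C(C)=O | intermediate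
18 | dichlorodi(propan-2-yl)silane | CC(C)[Si](Cl)(Cl)C(C)C | starting material
19 | (3S,4S,5R)-4-acetyl-5-[(1Z)-3-{[tert-butyl(dimethyl)silyl]oxy}-2-(4-{[chlorodi(propan-2-yl)silyl]oxy}-5-methylfuran-2-yl)prop-1-en-1-yl]-3-[(phenylsulfanyl)methyl]oxolan-2-one | Cc1oc(cc1O[Si](Cl)(C(C)C)C(C)C)/C(CO[Si](C)(C)C(C)(C)C)=C\[C@H]2OC(=O)[C@@H](CSc3ccccc3)[C@@H]2C(C)=O | intermediate (not isolated)
20 | diisopropylsilylene-bridged bis-enol ether: the 3-oxygen of the 2-methyl-5-alkenylfuran (on C1) and the oxygen of the C8(=C9H2) enol ether are joined through Si(iPr)2 in an eleven-membered ring; trans-lactone with C11 bearing CH2SPh, O15 TBS, Z C4=C5, (6R,7S,11S) | Cc1oc(cc1O[Si](C(C)C)(C(C)C)O3)/C(CO[Si](C)(C)C(C)(C)C)=C\[C@H]2OC(=O)[C@@H](CSc4ccccc4)[C@@H]2C3=C | intermediate (key-step precursor)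
21 | (4Z,6R,7S,10R,11S)-15-{[tert-butyl(dimethyl)silyl]oxy}-3,10-epoxy-1,8-dioxo-13-(phenylsulfanyl)germacra-2,4-dien-12,6-olide | O=C1C[C@@]2(C)OC(=CC2=O)/C(CO[Si](C)(C)C(C)(C)C)=C\[C@H]2OC(=O)[C@@H](CSc3ccccc3)[C@@H]21 | intermediate (key-step product)
22 | (4Z,6R,7R,8R,10R,11S)-15-{[tert-butyl(dimethyl)silyl]oxy}-3,10-epoxy-8-hydroxy-1-oxo-13-(phenylsulfanyl)germacra-2,4-dien-12,6-olide | O[C@@H]1C[C@@]2(C)OC(=CC2=O)/C(CO[Si](C)(C)C(C)(C)C)=C\[C@H]2OC(=O)[C@@H](CSc3ccccc3)[C@@H]21 | intermediate
23 | 2-methylprop-2-enoyl chloride (methacryloyl chloride) | C=C(C)C(=O)Cl | starting material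
24 | (4Z,6R,7R,8R,10R,11S)-15-{[tert-butyl(dimethyl)silyl]oxy}-3,10-epoxy-8-(2-methylprop-2-enoyloxy)-1-oxo-13-(phenylsulfanyl)germacra-2,4-dien-12,6-olide | C=C(C)C(=O)O[C@@H]1C[C@@]2(C)OC(=CC2=O)/C(CO[Si](C)(C)C(C)(C)C)=C\[C@H]2OC(=O)[C@@H](CSc3ccccc3)[C@@H]21 | intermediate
25 | sulfoxide of 24 (13-phenylsulfinyl; mixture at sulfur) | C=C(C)C(=O)O[C@@H]1C[C@@]2(C)OC(=CC2=O)/C(CO[Si](C)(C)C(C)(C)C)=C\[C@H]2OC(=O)[C@@H](CS(=O)c3ccccc3)[C@@H]21 | intermediate (not isolated)
26 | (4Z,6R,7R,8R,10R)-15-{[tert-butyl(dimethyl)silyl]oxy}-3,10-epoxy-8-(2-methylprop-2-enoyloxy)-1-oxogermacra-2,4,11(13)-trien-12,6-olide | C=C(C)C(=O)O[C@@H]1C[C@@]2(C)OC(=CC2=O)/C(CO[Si](C)(C)C(C)(C)C)=C\[C@H]2OC(=O)C(=C)[C@@H]21 | intermediate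
27 | (4Z,6R,7R,8R,10R)-3,10-epoxy-15-hydroxy-8-(2-methylprop-2-enoyloxy)-1-oxogermacra-2,4,11(13)-trien-12,6-olide | C=C(C)C(=O)O[C@@H]1C[C@@]2(C)OC(=CC2=O)/C(CO)=C\[C@H]2OC(=O)C(=C)[C@@H]21 | target

## Step count and least certain steps

Total step count: 16. Longest linear sequence: 15 (steps 1–3 and 5–16); step 4 is the one-step branch.

**Step 12 (key step, proposed new method).**
- What may go wrong: the radical cation may be consumed by intermolecular coupling, nitrate capture or desilylation before C9 reaches C10, because the seven-membered transition structure has to be attained inside a strained eleven-membered ring. Poor facial selectivity at C10 and competing electron transfer from sulfur are the next concerns.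
- Fallback (known chemistry, same C9–C10 bond by enolate alkylation): it sets out from acid 12. The acid chloride 13, made as in step 8, is treated with diazomethane to give the diazoketone F1, and HCl in Et2O converts this into the chloromethyl ketone F2. Carbonylative coupling with 15 under the conditions of step 9 gives the chloro hydroxy alkynone F3, and gold-catalysed cyclisation as in step 10 gives the chloro furanone F4. Cs2CO3 with catalytic NaI in MeCN at high dilution deprotonates only the furanone, and C-alkylation of the furanolate at C10 by the α-halo ketone closes ring A. The fallback rejoins the route at 21. C2-alkylation of 3(2H)-furanone enolates and ten-membered ring closure by intramolecular alkylation of stabilised carbanions are both established; O-alkylation and the C10 configuration would need watching.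

**Step 11.**
- What may go wrong: kinetic regiocontrol may be lost (enolisation towards C7, followed by epimerisation or β-elimination of the lactone carboxylate), intermolecular Si–O bond formation may give oligomers, and the bis-enol ether may hydrolyse during isolation.
- Fallback: it sets out from 17 and gives up the tether. LiN(iPr)2 (2.2 equiv) in the presence of Me3SiCl (internal quench, THF, −78 °C) gives the bis(trimethylsilyl) bis-enol ether F5, which is formed under the most reliable kinetic conditions and involves no macrocyclisation. Oxidation of F5 with (NH4)2Ce(NO3)6 and NaHCO3 at high dilution couples C9 with C10 intramolecularly. The fallback rejoins the route at 21.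

**Step 13.**
- What may go wrong: facial selectivity may be poor or reversed if the ten-membered ring presents the other face of the C8 carbonyl to the periphery, and the intermediate alkoxide may translactonise onto C12.
- Fallback: it sets out from 21. If hydride prefers the β face, the reduction is run to the 8-epi alcohol F6, which is esterified with methacrylic acid under Mitsunobu conditions (PPh3, diisopropyl azodicarboxylate, THF) with inversion at C8. The fallback rejoins the route at 24.

**Step 10.**
- What may go wrong: the sulfide may bind the gold catalyst and stall the cyclisation, or the activated alkynone may add a nucleophile across the C4=C5 enone instead.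
- Fallback: it sets out from 16 and uses the classical amine route. Et2NH in EtOH adds to the alkynone at C1 to give the enaminone F7. Aqueous AcOH then hydrolyses the enamine while the C10 hydroxyl condenses onto C3. The fallback rejoins the route at 17.

## Further compounds

F1 | step 12 | (3S,4S,5S)-4-(diazoacetyl)-5-[(1Z)-3-{[tert-butyl(dimethyl)silyl]oxy}-2-iodoprop-1-en-1-yl]-3-[(phenylsulfanyl)methyl]oxolan-2-one | I/C(CO[Si](C)(C)C(C)(C)C)=C\[C@H]1OC(=O)[C@@H](CSc2ccccc2)[C@@H]1C(=O)C=[N+]=[N-]
F2 | step 12 | (3S,4S,5S)-4-(chloroacetyl)-5-[(1Z)-3-{[tert-butyl(dimethyl)silyl]oxy}-2-iodoprop-1-en-1-yl]-3-[(phenylsulfanyl)methyl]oxolan-2-one | I/C(CO[Si](C)(C)C(C)(C)C)=C\[C@H]1OC(=O)[C@@H](CSc2ccccc2)[C@@H]1C(=O)CCl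
F3 | step 12 | 4-(chloroacetyl) analogue of 16 (both carbinol epimers) | CC(O)C#CC(=O)/C(CO[Si](C)(C)C(C)(C)C)=C\[C@H]1OC(=O)[C@@H](CSc2ccccc2)[C@@H]1C(=O)CCl
F4 | step 12 | 4-(chloroacetyl) analogue of 17 (both C10 epimers) | CC1OC(=CC1=O)/C(CO[Si](C)(C)C(C)(C)C)=C\[C@H]2OC(=O)[C@@H](CSc3ccccc3)[C@@H]2C(=O)CCl
F5 | step 11 | bis(trimethylsilyl) bis-enol ether of 17 (3-trimethylsilyloxyfuran and C8 trimethylsilyl enol ether) | Cc1oc(cc1O[Si](C)(C)C)/C(CO[Si](C)(C)C(C)(C)C)=C\[C@H]2OC(=O)[C@@H](CSc3ccccc3)[C@@H]2C(=C)O[Si](C)(C)C
F6 | step 13 | 8-epimer of 22 (8α-hydroxy) | O[C@H]1C[C@@]2(C)OC(=CC2=O)/C(CO[Si](C)(C)C(C)(C)C)=C\[C@H]2OC(=O)[C@@H](CSc3ccccc3)[C@@H]21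
F7 | step 10 | diethylamine adduct of 16 (E-enaminone, NEt2 on C1; both carbinol epimers) | CC(O)/C(N(CC)CC)=C\C(=O)/C(CO[Si](C)(C)C(C)(C)C)=C\[C@H]1OC(=O)[C@@H](CSc2ccccc2)[C@@H]1C(C)=O
A1 | alternative 1 | cis-fused decalin 3,8-diol (C3–C8 bond intact) with C1 ketone, C10 trimethylsilyl ether, O15 TBS ether and the trans α-methylene lactone; the cis-fusion face shown is arbitrary, since both carbinol centres are lost on cleavage | O[C@@]12C[C@](O[Si](C)(C)C)(C)C(=O)C[C@]1(O)C(CO[Si](C)(C)C(C)(C)C)=C[C@H]3OC(=O)C(=C)[C@@H]32
A2 | alternative 1 | ten-membered 1,3,8-trione with Z C4=C5, C10 trimethylsilyl ether, O15 TBS ether and trans α-methylene lactone | O=C1C[C@](O[Si](C)(C)C)(C)C(=O)CC(=O)/C(CO[Si](C)(C)C(C)(C)C)=C\[C@H]2OC(=O)C(=C)[C@@H]21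
A3 | alternative 2 | nine-membered lactone (O10 acylated by C3) with acetyl and methyl on C10, O8 triethylsilyl, O15 TBS | CC[Si](CC)(CC)O[C@@H]1C[C@](C)(C(C)=O)OC(=O)/C(CO[Si](C)(C)C(C)(C)C)=C\[C@H]2OC(=O)C(=C)[C@@H]21
A4 | alternative 2 | furanoheliangolide core, O8 triethylsilyl, O15 TBS | CC[Si](CC)(CC)O[C@@H]1C[C@@]2(C)OC(=CC2=O)/C(CO[Si](C)(C)C(C)(C)C)=C\[C@H]2OC(=O)C(=C)[C@@H]21
A5 | alternative 3 | acyclic diene: 2,2-disubstituted furanone with a 1-(TBS-oxymethyl)vinyl group on C3, and a C6-vinyl lactone lacking C13, O8 triethylsilyl | CC[Si](CC)(CC)O[C@H](C[C@@]1(C)OC(=CC1=O)C(=C)CO[Si](C)(C)C(C)(C)C)[C@H]1CC(=O)O[C@@H]1C=C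
A6 | alternative 3 | bridged furanone core with the 13-nor-11,13-dihydro lactone, O8 triethylsilyl, O15 TBS | CC[Si](CC)(CC)O[C@@H]1C[C@@]2(C)OC(=CC2=O)/C(CO[Si](C)(C)C(C)(C)C)=C\[C@H]2OC(=O)C[C@@H]21
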